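**Plan**

1. Retrosynthetic cuts, in order:
   - C16=C17 (Wittig)
   - C12–C13 (ring C; the 12,13-diol beside C16 is read as the aldol of a ring-D enediol with a C12 aldehyde)
   - C3–C4 (ring A, aldol)
   - C10–C1 together with O10–C19 (allylation/lactonisation)
   - C9–C11 and C5–C4 (enolate alkylations)
   - C6–C7 (nitro-Michael)
   - C5=C6 (aldol condensation)
   - C8–C9 (ester alkylation)
2. Forward order of the rings: D (bought as a cyclopentene) → B (spiro-annulated cyclopentenone) → γ-lactone → A → C, closed last.
3. Enabling feature: C8 is the spiro atom shared by ring B (C5, C6, C8, C9, C10) and ring D (C8, C14, C13, C16, C15). While C13 and C16 are equivalent (alkene, later 1,2-bis(silyloxy)alkene), ring D is locally mirror-symmetric, C8 is no stereocentre, and it is made by a simple alkylation.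
4. Key event: the C12 aldehyde on the α-oriented C9 side chain is attacked only by the enol carbon on the arm cis to that chain. This closes ring C and the bicyclo[3.2.1]octane, makes C8 a quaternary stereocentre, sets C12 and C13, and leaves C16 as the ketone that takes up C17.
5. Stereochemistry: C6 comes from organocatalysis. C5, C9 and C10 follow by relay around the cyclopentanone. C4 is set by the tether, C3 by hydride, and C8/C12/C13 by the key step. The mixtures at C3 and in the acyloin are funnelled into single compounds, and the C4 configuration set in step 8 is erased and reset in step 13.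

Key step: step 20

Numbering: all intermediates carry the gibberellane atom numbers of the target. α is the face of the lactone oxygen O10; β is the face of H5 and H9.

Catalyst: of the two pseudo-enantiomeric cinchona primary amines, step 5 uses the one that gives the configuration drawn, (S)-9.

**Step 1**
Reactants: 1 methyl cyclopent-3-ene-1-carboxylate; 2 allyl bromide
Product: 4 methyl 1-allylcyclopent-3-ene-1-carboxylate, via lithium enolate 3 (not isolated)
Conditions: LDA, THF, −78 °C; then 2, −78 °C → rt
Reagents that add atoms: lithium diisopropylamide, CC(C)N([Li])C(C)C (lithium stays only in 3)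
Why: Ester enolate alkylation (SN2) builds the quaternary carbon C8, which is no stereocentre because ring D is symmetric.

**Step 2**
Reactants: 4 methyl 1-allylcyclopent-3-ene-1-carboxylate
Product: 5 1-allylcyclopent-3-ene-1-carbaldehyde
Conditions: DIBAL-H, CH2Cl2, −78 °C; aqueous work-up
Reagents that add atoms: none
Why: Partial DIBAL-H reduction of a hindered α-quaternary ester at low temperature should stop at the aldehyde oxidation level (future C6).

**Step 3**
Reactants: 5 1-allylcyclopent-3-ene-1-carbaldehyde
Product: 6 1-(2-oxopropyl)cyclopent-3-ene-1-carbaldehyde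
Conditions: PdCl2 (cat.), CuCl (cat.), O2 (1 atm), DMF/H2O, rt
Reagents that add atoms: water, O
Why: The Tsuji–Wacker oxidation prefers the terminal monosubstituted alkene to the cyclic 1,2-disubstituted one and gives the methyl ketone (Markovnikov).

**Step 4**
Reactants: 6 1-(2-oxopropyl)cyclopent-3-ene-1-carbaldehyde
Product: 7 spiro[4.4]nona-3,7-dien-2-one
Conditions: aq KOH (cat.), THF/Et2O, reflux
Reagents that add atoms: none
Why: Intramolecular aldol condensation of the 1,4-keto aldehyde, in which the non-enolisable aldehyde is the only acceptor, closes ring B as an achiral 4,4-disubstituted cyclopentenone.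

**Step 5**
Reactants: 7 spiro[4.4]nona-3,7-dien-2-one; 8 nitromethane
Product: 9 (4S)-4-(nitromethyl)spiro[4.4]non-7-en-2-one
Conditions: 9-amino-9-deoxy-epi-quinine or 9-amino-9-deoxy-epi-quinidine (20 mol %, whichever leads to (S)-9), PhCO2H (40 mol %), 8 (excess), THF, 40 °C
Reagents that add atoms: none
Why: In the iminium-catalysed asymmetric Michael addition of nitromethane to a cyclic enone, the chiral primary amine shields one face of the iminium ion and thereby sets C6, the only centre not obtained by relay.

**Step 6**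
Reactants: 9 (4S)-4-(nitromethyl)spiro[4.4]non-7-en-2-one
Product: 10 (1S)-3-oxospiro[4.4]non-7-ene-1-carboxylic acid
Conditions: NaNO2, AcOH, DMSO, 35 °C
Reagents that add atoms: sodium nitrite, [Na+].[O-]N=O
Why: The nitrite-mediated oxidative (Nef-type) conversion of a primary nitroalkane into the carboxylic acid runs under nearly neutral conditions that should spare the ketone, the alkene and the C6 configuration.

**Step 7**
Reactants: 10 (1S)-3-oxospiro[4.4]non-7-ene-1-carboxylic acid
Product: 11 2-(trimethylsilyl)ethyl (1S)-3-oxospiro[4.4]non-7-ene-1-carboxylate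
Conditions: DCC, DMAP (cat.), Me3SiCH2CH2OH, CH2Cl2, 0 °C → rt
Reagents that add atoms: 2-(trimethylsilyl)ethanol, C[Si](C)(C)CCO
Why: Steglich esterification masks C7 as a fluoride-labile ester that can leave together with the silyl ethers in the last step.

**Step 8**
Reactants: 11 2-(trimethylsilyl)ethyl (1S)-3-oxospiro[4.4]non-7-ene-1-carboxylate; 12 ethyl (2S)-2-(trifluoromethylsulfonyloxy)propanoate
Product: 14 keto diester (C10 ketone, 6β-CO2CH2CH2SiMe3, 5α-CH(CH3)CO2Et), via C5 lithium enolate 13 (not isolated)
Conditions: LDA, THF, −78 °C; then 12, −78 → −30 °C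
Reagents that add atoms: lithium diisopropylamide, CC(C)N([Li])C(C)C (lithium stays only in 13)
Why: Kinetic deprotonation should occur at C5 because C9–H2 is neopentyl, and SN2 alkylation by the reactive secondary triflate occurs anti to the 6β-ester, which sets C5 (trans), while the C4 configuration (inversion) is erased in step 13.

**Step 9**
Reactants: 14 keto diester; 15 2-bromo-N,N-diethylacetamide
Product: 17 keto amide (14 carrying 9α-CH2CONEt2), via C9 lithium enolate 16 (not isolated)
Conditions: LDA, THF/DMPU, −78 °C; then 15, −78 → 0 °C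
Reagents that add atoms: lithium diisopropylamide, CC(C)N([Li])C(C)C (lithium stays only in 16)
Why: Kinetic enolisation at the only remaining α-CH2 is followed by SN2 alkylation, and the trans-diequatorial C5/C6 groups lock the envelope so that the β arm (C15) of the spiro ring is pseudoaxial and shields the β face, so the electrophile should enter α and set C9 cis to the C5 chain.

**Step 10**
Reactants: 17 keto amide; 2 allyl bromide
Product: 19 allyl lactone (10β-allyl, 19,10-γ-lactone cis-fused to ring B), via hydroxy ester 18 (not isolated)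
Conditions: Zn dust, 2, THF, 0 °C → rt; aq NH4Cl; then CSA (cat.), toluene, 60 °C
Reagents that add atoms: none
Why: The ester- and amide-tolerant Barbier allylation attacks the ketone from the β face, opposite to both α side chains at C5 and C9, which sets C10, and the α-oriented O10 lies cis to the propanoate chain and closes the γ-lactone by 5-exo-trig acyl substitution.

**Step 11**
Reactants: 19 allyl lactone
Product: 21 primary alcohol (10β-CH2CH2CH2OH), via B-alkyl-9-BBN adduct 20 (not isolated)
Conditions: 9-BBN, THF, 0 °C → rt; then 30 % H2O2, aq NaOH, 0 °C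
Reagents that add atoms: 9-borabicyclo[3.3.1]nonane, [H]B1C2CCCC1CCC2 (boron stays only in 20); hydrogen peroxide, OO
Why: In the hydroboration–oxidation, 9-BBN distinguishes the terminal allyl group from the cyclopentene by its large rate preference for monosubstituted alkenes and places the oxygen on C3.

**Step 12**
Reactants: 21 primary alcohol
Product: 22 aldehyde (C3 = CHO)
Conditions: Dess–Martin periodinane, CH2Cl2, rt
Reagents that add atoms: none
Why: Dess–Martin oxidation takes the primary alcohol to the aldehyde without touching alkene, lactone, ester or amide.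

**Step 13**
Reactants: 22 aldehyde
Product: 23 tricyclic aldol (rings A, B and lactone; C3 epimers)
Conditions: K2CO3 (cat.), MeOH, 0 °C → rt, high dilution
Reagents that add atoms: none
Why: The intramolecular aldol addition (6-enolexo-exo-trig) of the lactone enolate to the C3 aldehyde is run under equilibrating conditions, as in the aldol equilibrium that epimerises C3 of 3-hydroxygibberellins in base, and the C1–C3 tether reaches only one face of the enolate, which sets the quaternary C4, while C3 forms as a mixture.

**Step 14**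
Reactants: 23 tricyclic aldol
Product: 24 3-ketone (β-keto lactone)
Conditions: Dess–Martin periodinane, CH2Cl2, rt
Reagents that add atoms: none
Why: Dess–Martin oxidation converges both C3 epimers to one β-keto lactone whose C4 is quaternary and cannot epimerise.

**Step 15**
Reactants: 24 3-ketone
Product: 25 3β-alcohol
Conditions: K-Selectride, THF, −78 °C; H2O
Reagents that add atoms: none
Why: The bulky trialkylborohydride attacks the cyclohexanone along the equatorial trajectory and should give the axial 3β-alcohol (anti to C19), with lactone, ester and amide untouched at −78 °C.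

**Step 16**
Reactants: 25 3β-alcohol
Product: 26 3β-TBS ether
Conditions: TBSOTf, 2,6-lutidine, CH2Cl2, 0 °C
Reagents that add atoms: tert-butyldimethylsilyl triflate, CC(C)(C)[Si](C)(C)OS(=O)(=O)C(F)(F)F
Why: Silylation with the reactive silyl triflate protects the hindered axial alcohol against the later oxidation and blocks retro-aldol opening of ring A.

**Step 17**
Reactants: 26 3β-TBS ether
Product: 27 ring-D acyloins (13/16-hydroxy ketone, mixture of four regio- and stereoisomers)
Conditions: RuCl3 (1 mol %), Oxone, NaHCO3, EtOAc/MeCN/H2O, rt, short contact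
Reagents that add atoms: potassium peroxymonosulfate (Oxone), [K+].[O-]S(=O)(=O)OO
Why: RuO4-catalysed ketohydroxylation of the only remaining alkene is much faster than oxidation of amide N-alkyl groups, and the isomers need no separation because all converge in step 18.

**Step 18**
Reactants: 27 ring-D acyloins
Product: 28 13,16-bis(TBS) enediol ether (C13=C16)
Conditions: TBSOTf, Et3N, CH2Cl2, 0 °C → rt
Reagents that add atoms: tert-butyldimethylsilyl triflate, CC(C)(C)[Si](C)(C)OS(=O)(=O)C(F)(F)F
Why: O-silylation is followed by soft enolisation (thermodynamic silyl enol ether formation), which removes the oxygen-acidified carbinol C–H rather than the neopentyl α′-CH2 next to C8, so all four acyloins give the same tetrasubstituted enediol ether, in which ring D is again symmetric and C8 is no stereocentre.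

**Step 19**
Reactants: 28 13,16-bis(TBS) enediol ether
Product: 29 aldehyde (C12 = CHO)
Conditions: Cp2Zr(H)Cl (Schwartz reagent), THF, rt; H2O, short Et3N-deactivated silica plug
Reagents that add atoms: none
Why: Hydrozirconation of the tertiary amide carbonyl followed by hydrolysis gives the aldehyde chemoselectively beside ester, lactone, silyl ethers and the tetrasubstituted enol ether, under non-acidic and non-oxidising conditions.

**Step 20**
Reactants: 29 aldehyde
Product: 30 tetracyclic 16-ketone (12α,13-bis-OTBS, 3β-OTBS, 7-TMSE ester)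
Conditions: HNTf2 (5 mol %), CH2Cl2 (high dilution), −78 °C; pyridine quench
Reagents that add atoms: none
Why: HNTf2 is converted by the enol silane into TBSNTf2, which silylates the aldehyde oxygen; C13 of the 1,2-bis(silyloxy)cyclopentene then adds to C12 and the silyl group on O16 is passed on as chain carrier, so 30 forms without loss of atoms (silyl-transfer Mukaiyama aldol addition). The closest known reaction type is the Lewis-acid-mediated aldol addition of 1,2-bis(trimethylsilyloxy)cycloalkenes to aldehydes and acetals, used here intramolecularly. Ring C (C8, C9, C11, C12, C13, C14) closes in the 6-(enolexo)-exo-trig mode and completes the bicyclo[3.2.1]octane. The selectivity needed is between the two diastereotopic enol carbons of the locally symmetric ring D: the C11–C12 chain is α on C9 and reaches only the carbon on the α arm (C14) through a cis-fused hydrindane-like array, whereas the other carbon would need a trans-fused bridged array, so C8 is desymmetrised in the natural sense and the bridgehead C13 is fixed by the tether (attack on the face of ring D that looks at C9). C12 is controlled by the open antiperiplanar transition state, in which the bulky silylated oxygen points away from C16 and its silyloxy group while H12 takes the crowded sector between O13 and C16, giving the axial 12α-oxygen cis to O13. Catalytic acid, −78 °C and high dilution suppress acyl migration of the adduct and intermolecular aldol addition.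

**Step 21**
Reactants: 30 tetracyclic 16-ketone; 31 methyltriphenylphosphonium bromide
Product: 32 16-methylene compound (fully protected target)
Conditions: 31, KOtBu, THF, 0 °C; then 30, rt → 50 °C
Reagents that add atoms: none
Why: The Wittig methylenation of 16-oxo gibberellin-type ketones is well precedented, and here C13 bears no hydrogen and O12/O13 are silylated, so neither elimination nor retro-aldol cleavage can compete.

**Step 22**
Reactants: 32 16-methylene compound
Product: 33 CNP0260503.1 (target)
Conditions: TBAF, AcOH (1:1), THF, rt → 45 °C; work-up at pH 3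
Reagents that add atoms: none
Why: Fluoride cleaves the three silyl ethers and fragments the 2-(trimethylsilyl)ethyl ester in one operation, and the acetic acid buffer avoids free alkoxide at O3 (retro-aldol epimerisation) as well as the strong acid that would rearrange the 13-hydroxy-16-ene unit.

**Compound list**

1 | methyl cyclopent-3-ene-1-carboxylate | COC(=O)C1CC=CC1 | starting material
2 | allyl bromide | C=CCBr | starting material
3 | lithium enolate of 1 | COC(O[Li])=C1CC=CC1 | intermediate
4 | methyl 1-allylcyclopent-3-ene-1-carboxylate | COC(=O)C1(CC=C)CC=CC1 | intermediate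
5 | 1-allylcyclopent-3-ene-1-carbaldehyde | O=CC1(CC=C)CC=CC1 | intermediate
6 | 1-(2-oxopropyl)cyclopent-3-ene-1-carbaldehyde | CC(=O)CC1(C=O)CC=CC1 | intermediate
7 | spiro[4.4]nona-3,7-dien-2-one | O=C1C=CC2(C1)CC=CC2 | intermediate
8 | nitromethane | C[N+](=O)[O-] | starting material
9 | (4S)-4-(nitromethyl)spiro[4.4]non-7-en-2-one | O=C1CC2(CC=CC2)[C@@H](C[N+](=O)[O-])C1 | intermediate
10 | (1S)-3-oxospiro[4.4]non-7-ene-1-carboxylic acid | O=C1CC2(CC=CC2)[C@@H](C(=O)O)C1 | intermediate
11 | 2-(trimethylsilyl)ethyl (1S)-3-oxospiro[4.4]non-7-ene-1-carboxylate | O=C1CC2(CC=CC2)[C@@H](C(=O)OCC[Si](C)(C)C)C1 | intermediate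
12 | ethyl (2S)-2-(trifluoromethylsulfonyloxy)propanoate | CCOC(=O)[C@H](C)OS(=O)(=O)C(F)(F)F | starting material
13 | C5 lithium enolate of 11 | [Li]OC1=C[C@H](C(=O)OCC[Si](C)(C)C)C2(CC=CC2)C1 | intermediate
14 | keto diester (5α-CH(CH3)CO2Et, 6β-ester, C10 ketone) | O=C1CC2(CC=CC2)[C@@H](C(=O)OCC[Si](C)(C)C)[C@@H]1[C@H](C)C(=O)OCC | intermediate
15 | 2-bromo-N,N-diethylacetamide | CCN(CC)C(=O)CBr | starting material
16 | C9 lithium enolate of 14 | [Li]OC1=CC2(CC=CC2)[C@@H](C(=O)OCC[Si](C)(C)C)[C@@H]1[C@H](C)C(=O)OCC | intermediate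
17 | keto amide (9α-CH2CONEt2) | O=C1[C@H](CC(=O)N(CC)CC)C2(CC=CC2)[C@@H](C(=O)OCC[Si](C)(C)C)[C@@H]1[C@H](C)C(=O)OCC | intermediate
18 | hydroxy ester (10β-allyl, 10α-OH) | C=CC[C@@]1(O)[C@H](CC(=O)N(CC)CC)C2(CC=CC2)[C@@H](C(=O)OCC[Si](C)(C)C)[C@@H]1[C@H](C)C(=O)OCC | intermediate
19 | allyl lactone | CCN(CC)C(=O)C[C@H]2[C@@]1(CC=C)OC(=O)[C@@H](C)[C@H]1[C@H](C(=O)OCC[Si](C)(C)C)C23CC=CC3 | intermediate
20 | B-alkyl-9-BBN adduct of 19 | CCN(CC)C(=O)C[C@H]2[C@@]1(CCCB4C5CCCC4CCC5)OC(=O)[C@@H](C)[C@H]1[C@H](C(=O)OCC[Si](C)(C)C)C23CC=CC3 | intermediate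
21 | primary alcohol | CCN(CC)C(=O)C[C@H]2[C@@]1(CCCO)OC(=O)[C@@H](C)[C@H]1[C@H](C(=O)OCC[Si](C)(C)C)C23CC=CC3 | intermediate
22 | C3 aldehyde | CCN(CC)C(=O)C[C@H]2[C@@]1(CCC=O)OC(=O)[C@@H](C)[C@H]1[C@H](C(=O)OCC[Si](C)(C)C)C23CC=CC3 | intermediate
23 | tricyclic aldol (C3 epimers) | CCN(CC)C(=O)C[C@H]2[C@@]13CCC(O)[C@@](C)(C(=O)O1)[C@H]3[C@H](C(=O)OCC[Si](C)(C)C)C24CC=CC4 | intermediate
24 | 3-ketone | CCN(CC)C(=O)C[C@H]2[C@@]13CCC(=O)[C@@](C)(C(=O)O1)[C@H]3[C@H](C(=O)OCC[Si](C)(C)C)C24CC=CC4 | intermediate
25 | 3β-alcohol | CCN(CC)C(=O)C[C@H]2[C@@]13CC[C@H](O)[C@@](C)(C(=O)O1)[C@H]3[C@H](C(=O)OCC[Si](C)(C)C)C24CC=CC4 | intermediate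
26 | 3β-TBS ether | CCN(CC)C(=O)C[C@H]2[C@@]13CC[C@H](O[Si](C)(C)C(C)(C)C)[C@@](C)(C(=O)O1)[C@H]3[C@H](C(=O)OCC[Si](C)(C)C)C24CC=CC4 | intermediate
27 | ring-D acyloins (four isomers, C8 and carbinol centre undefined) | CCN(CC)C(=O)C[C@H]2[C@@]13CC[C@H](O[Si](C)(C)C(C)(C)C)[C@@](C)(C(=O)O1)[C@H]3[C@H](C(=O)OCC[Si](C)(C)C)C24CC(O)C(=O)C4 | intermediate
28 | 13,16-bis(TBS) enediol ether | CCN(CC)C(=O)C[C@H]2[C@@]13CC[C@H](O[Si](C)(C)C(C)(C)C)[C@@](C)(C(=O)O1)[C@H]3[C@H](C(=O)OCC[Si](C)(C)C)C24CC(O[Si](C)(C)C(C)(C)C)=C(O[Si](C)(C)C(C)(C)C)C4 | intermediate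
29 | C12 aldehyde | O=CC[C@H]2[C@@]13CC[C@H](O[Si](C)(C)C(C)(C)C)[C@@](C)(C(=O)O1)[C@H]3[C@H](C(=O)OCC[Si](C)(C)C)C24CC(O[Si](C)(C)C(C)(C)C)=C(O[Si](C)(C)C(C)(C)C)C4 | intermediate
30 | tetracyclic 16-ketone (3β,12α,13-tris-OTBS, 7-TMSE ester) | O=C1C[C@]23C[C@@]1(O[Si](C)(C)C(C)(C)C)[C@@H](O[Si](C)(C)C(C)(C)C)C[C@H]2[C@@]12CC[C@H](O[Si](C)(C)C(C)(C)C)[C@@](C)(C(=O)O1)[C@H]2[C@@H]3C(=O)OCC[Si](C)(C)C | intermediate
31 | methyltriphenylphosphonium bromide | C[P+](c1ccccc1)(c1ccccc1)c1ccccc1.[Br-] | starting material
32 | 16-methylene compound (fully protected target) | C=C1C[C@]23C[C@@]1(O[Si](C)(C)C(C)(C)C)[C@@H](O[Si](C)(C)C(C)(C)C)C[C@H]2[C@@]12CC[C@H](O[Si](C)(C)C(C)(C)C)[C@@](C)(C(=O)O1)[C@H]2[C@@H]3C(=O)OCC[Si](C)(C)C | intermediate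
33 | CNP0260503.1, 3β,12α,13-trihydroxy-20-norgibberell-16-ene-7,19-dioic acid 19,10-lactone | C=C1C[C@]23C[C@@]1(O)[C@@H](O)C[C@H]2[C@@]12CC[C@H](O)[C@@](C)(C(=O)O1)[C@H]2[C@@H]3C(=O)O | target

Total step count: 22. Longest linear sequence: 22 steps (from 1).

**Steps most likely to fail**

**Step 20.** The facial selectivity at the aldehyde carbon C12 may erode, or the adduct may suffer acid-induced acyl migration. In the fallback, C12 is set by hydride instead of by the aldol.
- The fallback sets out from 29. Stoichiometric BF3·OEt2 in CH2Cl2 at −78 °C should close ring C to the 12-hydroxy-13-silyloxy 16-ketone F1, whatever the outcome at C12.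
- Non-basic Lombardo methylenation (Zn, CH2Br2, TiCl4) avoids retro-aldol cleavage and gives the 12-hydroxy-16-methylene compound F2.
- Dess–Martin oxidation gives the 12-ketone F3.
- L-Selectride is kept off the α face by the syn-axial C9–C10 bond and should give the axial 12α-alcohol F4.
- TBSOTf/2,6-lutidine returns to the route at 32.

**Step 18.** Enolisation may occur away from the carbinol carbon, which would give the regioisomeric enol silane. In the fallback, the enediol level is reached by reduction instead of by deprotonation.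
- The fallback sets out from 27. Cu(OAc)2 in AcOH/MeOH oxidises all acyloin isomers to the symmetric 1,2-dione F5.
- Two-electron reduction with SmI2 (THF, −78 °C) gives the samarium enediolate F6.
- O-silylation of F6 in the same flask with TBSOTf returns to the route at 28.

**Step 9.** The SN2 reaction at the neopentyl enolate carbon may be sluggish, with proton transfer and loss of facial control. In the fallback, the C9–C11 bond is made by a radical instead of by an SN2 step.
- The fallback sets out from 14. The kinetic enolate 16 is trapped with TMSCl as the trimethylsilyl enol ether F7.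
- The carbamoylmethyl radical is generated from 15 under photoredox conditions (fac-Ir(ppy)3, blue light, 2,6-lutidine, MeCN). It adds to C9 of F7 from the same less shielded α face.
- Loss of the silyl group returns to the route at 17.

**Further compounds**

F1 | step 20 | 12-hydroxy-13-silyloxy 16-ketone (C12 epimers) | O=C1C[C@]23C[C@@]1(O[Si](C)(C)C(C)(C)C)C(O)C[C@H]2[C@@]12CC[C@H](O[Si](C)(C)C(C)(C)C)[C@@](C)(C(=O)O1)[C@H]2[C@@H]3C(=O)OCC[Si](C)(C)C
F2 | step 20 | 12-hydroxy-16-methylene compound (C12 epimers) | C=C1C[C@]23C[C@@]1(O[Si](C)(C)C(C)(C)C)C(O)C[C@H]2[C@@]12CC[C@H](O[Si](C)(C)C(C)(C)C)[C@@](C)(C(=O)O1)[C@H]2[C@@H]3C(=O)OCC[Si](C)(C)C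
F3 | step 20 | 12-ketone | C=C1C[C@]23C[C@@]1(O[Si](C)(C)C(C)(C)C)C(=O)C[C@H]2[C@@]12CC[C@H](O[Si](C)(C)C(C)(C)C)[C@@](C)(C(=O)O1)[C@H]2[C@@H]3C(=O)OCC[Si](C)(C)C
F4 | step 20 | 12α-alcohol | C=C1C[C@]23C[C@@]1(O[Si](C)(C)C(C)(C)C)[C@@H](O)C[C@H]2[C@@]12CC[C@H](O[Si](C)(C)C(C)(C)C)[C@@](C)(C(=O)O1)[C@H]2[C@@H]3C(=O)OCC[Si](C)(C)C
F5 | step 18 | ring-D 1,2-dione | CCN(CC)C(=O)C[C@H]2[C@@]13CC[C@H](O[Si](C)(C)C(C)(C)C)[C@@](C)(C(=O)O1)[C@H]3[C@H](C(=O)OCC[Si](C)(C)C)C24CC(=O)C(=O)C4
F6 | step 18 | samarium enediolate | CCN(CC)C(=O)C[C@H]2[C@@]13CC[C@H](O[Si](C)(C)C(C)(C)C)[C@@](C)(C(=O)O1)[C@H]3[C@H](C(=O)OCC[Si](C)(C)C)C24CC(O[Sm](I)I)=C(O[Sm](I)I)C4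
F7 | step 9 | trimethylsilyl enol ether of 14 (C9=C10) | C[Si](C)(C)OC1=CC2(CC=CC2)[C@@H](C(=O)OCC[Si](C)(C)C)[C@@H]1[C@H](C)C(=O)OCC
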